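Ring A (C3a, C4, C5, C6, C7, C7a; benzofuran numbering) is opened at C3a-C4 and C6-C7. C4-C5-C6 then leaves as a gem-diprenylated malonyl dielectrophile. What remains is a beta-alkoxy enone that already holds ring B (O1, C2, C3), the C2 stereocentre and the isobutyryl group. The feature exploited is that C3a and C7 are the gamma and alpha carbons of this push-pull system, so one operation acylates both and builds ring A with C5 delivered ready-made. The precursor is an (S)-configured (E)-acylmethylidene-oxolane from an (S)-glycidate-derived epoxide, activated in the flask as its silyl dienol ether so that C3a reacts first.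

Key step: step 8

Assumption: atom labels O1 to C7a follow the benzofuran numbering of the target at every stage. The chelated Z enol drawn for 19 is taken as the tautomer obtained after acidic work-up. C2 of the target is S, and this descriptor holds from 7 to 19 because no bond to that carbon is broken and the priority order (oxygen, then the carbon that becomes CMe2O, then CH2, then H) never changes.

Step 1
Reactants: 1 diethyl malonate; 2 prenyl bromide (1-bromo-3-methylbut-2-ene)
Product: 4 diethyl 2,2-bis(3-methylbut-2-enyl)malonate, via monoprenyl malonate 3 (not isolated)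
Conditions: NaH (2.3 equiv), 2 (2.2 equiv), THF, 0 °C to 50 °C
Reagents that add atoms: none
Why: Malonic ester synthesis, in which the sodium enolate displaces the primary allylic bromide by SN2 at its CH2 terminus, and 3, still carrying one acidic hydrogen, is deprotonated and alkylated a second time in the same flask.

Step 2
Reactants: 4 diethyl 2,2-bis(3-methylbut-2-enyl)malonate
Product: 5 2,2-bis(3-methylbut-2-enyl)malonic acid
Conditions: KOH (6 equiv), EtOH/H2O, reflux; 1 M HCl to pH 2, 0 °C
Reagents that add atoms: potassium hydroxide, [K+].[OH-]
Why: Saponification of a hindered dialkylmalonate needs excess hydroxide and heat, which the isolated trisubstituted alkenes tolerate, and the brief cold acidification avoids both lactonisation onto a prenyl group and decarboxylation.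

Step 3
Reactants: 5 2,2-bis(3-methylbut-2-enyl)malonic acid
Product: 6 2,2-bis(3-methylbut-2-enyl)malonyl dichloride (fragment 2)
Conditions: 1-chloro-N,N,2-trimethylprop-1-en-1-amine (2.2 equiv), CH2Cl2, 0 °C to rt; amide co-product removed at 0.1 mbar
Reagents that add atoms: 1-chloro-N,N,2-trimethylprop-1-en-1-amine, CC(C)=C(Cl)N(C)C
Why: Acid chloride formation with an alpha-chloroenamine runs under neutral conditions and gives only an amide beside the product, so no HCl is present that could add to the prenyl alkenes.

Step 4
Reactants: 7 methyl (S)-glycidate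
Product: 9 (S)-2-(oxiran-2-yl)propan-2-ol, via epoxy ketone 8 (not isolated)
Conditions: MeMgCl (2.3 equiv), THF, −78 to −30 °C; sat. aq. NH4Cl; ether extract concentrated cold
Reagents that add atoms: methylmagnesium chloride, C[Mg]Cl
Why: Double Grignard addition to the ester is much faster at low temperature than attack on the epoxide, and the stereocentre taken from 7 is kept because none of its bonds is broken and an oxiranyl C-H is not enolised.

Step 5
Reactants: 9 (S)-2-(oxiran-2-yl)propan-2-ol
Product: 10 (S)-triethyl{[2-(oxiran-2-yl)propan-2-yl]oxy}silane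
Conditions: Et3SiOTf (1.2 equiv), 2,6-lutidine (1.8 equiv), CH2Cl2, −78 to 0 °C
Reagents that add atoms: triethylsilyl triflate, CC[Si](CC)(CC)OS(=O)(=O)C(F)(F)F
Why: Silylation of a tertiary alcohol with a silyl triflate and a hindered pyridine is fast at a temperature where the epoxide stays closed, and it blocks the tertiary oxygen so that only the secondary one can later close ring B.

Step 6
Reactants: 11 5-methylhexane-2,4-dione; 10 (S)-triethyl{[2-(oxiran-2-yl)propan-2-yl]oxy}silane
Product: 13 (S)-8-hydroxy-2,9-dimethyl-9-(triethylsilyloxy)decane-3,5-dione, via dilithio dianion 12 (not isolated)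
Conditions: 11 (1.5 equiv), LiN(iPr)2 (3.1 equiv), THF, 0 °C; 10 (1.0 equiv), −78 to 0 °C; AcOH, −20 °C
Reagents that add atoms: none
Why: Gamma-alkylation of a beta-diketone dianion, in which the second deprotonation takes the methyl group rather than the isopropyl methine, the terminal carbanion opens the epoxide by SN2 at its CH2 (C-O bond at the stereocentre untouched, S retained), and working at or below 0 °C followed by a cold acetic acid quench should keep the lithium alkoxide from taking over the neighbouring silyl group.

Step 7
Reactants: 13 (S)-8-hydroxy-2,9-dimethyl-9-(triethylsilyloxy)decane-3,5-dione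
Product: 15 (S,E)-3-methyl-1-[5-(2-triethylsilyloxypropan-2-yl)oxolan-2-ylidene]butan-2-one (fragment 1), via cyclic hemiketal 14 (not isolated)
Conditions: pyridinium p-toluenesulfonate (0.1 equiv), 4 Å molecular sieves, toluene, 60 °C
Reagents that add atoms: none
Why: Acid-catalysed cyclodehydration, in which the secondary hydroxyl adds 5-exo-trig to the nearer ketone (future C7a), loss of water gives the conjugated vinylogous ester, equilibration favours the E isomer with the carbonyl anti to O1, and a weak acid in a dry aprotic medium spares the tertiary silyl ether.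

Step 8
Reactants: 15 (S,E)-3-methyl-1-[5-(2-triethylsilyloxypropan-2-yl)oxolan-2-ylidene]butan-2-one (fragment 1); 6 2,2-bis(3-methylbut-2-enyl)malonyl dichloride (fragment 2)
Product: 18 O-triethylsilyl garcinielliptone HD, via silyl dienol ether 16 (not isolated), via C3a-acylated acid chloride 17 (not isolated)
Conditions: 15, Et3N (1.3 equiv), Me3SiOTf (1.5 equiv), CH2Cl2, 0 °C; added over 2 h to 6 (1.05 equiv), CH2Cl2 (0.01 M), −78 to 0 °C; DBU (3 equiv), 0 °C to rt; cold aq. citric acid
Reagents that add atoms: none
Why: Proposed new method: Me3SiOTf silylates the enone oxygen of 15 and Et3N removes a ring proton at the future C3a (soft enolisation to the extended dienol silane 16); the terminal diene carbon C3a, pushed by O1 and by the vinylogous silyloxy group, attacks one acyl chloride of 6 under catalysis by the surplus Me3SiOTf (C3a-C4, loss of Me3SiCl) to give 17, and DBU then removes the now acidic C3a-H so that the extended enolate attacks the second acyl chloride through C7 (C6-C7) and the product rests as its triketone enolate until the acidic work-up delivers the chelated enol. The closest known reaction types are the terminal-carbon acylation of 1,3-bis(silyloxy)-1,3-dienes by acid chlorides and the Effenberger cyclisation of enol silanes with malonyl dichloride, neither of which has been applied to a diene derived from an alkylidene-oxolane. Ring A closes in the 6-(enolendo)-exo-trig mode, helped by ring B, which ties O1 to C3 and thereby holds C4 and C7 on the same side of the C3a-C7a bond. No stereocentre is formed, since C3a is sp3 only in 17 and becomes planar again, while C2 has no acidic hydrogen and lies away from every bond that changes. The step needs C- rather than O-acylation and the order gamma before alpha: had C7 reacted first, the isobutyryl enolate oxygen could close a six-membered enol lactone, whereas in 17 an oxygen closure would have to be four- or eight-membered, so only the carbocycle is within reach. The isopropyl methine should stay out because allylic strain keeps its C-H in the plane of the pi system and the linear diene is the more stable one, 6 has no alpha hydrogen and cannot form a ketene, slow addition of 16 to 6 at high dilution limits 2:1 adducts, and the base is sized for the HCl released plus the acidic product.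

Step 9
Reactants: 18 O-triethylsilyl garcinielliptone HD
Product: 19 garcinielliptone HD
Conditions: HF·pyridine, pyridine, THF, 0 °C to rt
Reagents that add atoms: none
Why: Fluoride-induced silyl ether cleavage, driven by the strong Si-F bond, should free the tertiary alcohol, and pyridine-buffered HF is too weak an acid to protonate the prenyl alkenes or to disturb the vinylogous ester, the enol or C2.

Compound list
1 | diethyl malonate | CCOC(=O)CC(=O)OCC | starting material
2 | prenyl bromide (1-bromo-3-methylbut-2-ene) | CC(C)=CCBr | starting material
3 | diethyl 2-(3-methylbut-2-enyl)malonate (not isolated) | CCOC(=O)C(CC=C(C)C)C(=O)OCC | intermediate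
4 | diethyl 2,2-bis(3-methylbut-2-enyl)malonate | CCOC(=O)C(CC=C(C)C)(CC=C(C)C)C(=O)OCC | intermediate
5 | 2,2-bis(3-methylbut-2-enyl)malonic acid | CC(C)=CCC(CC=C(C)C)(C(=O)O)C(=O)O | intermediate
6 | 2,2-bis(3-methylbut-2-enyl)malonyl dichloride (fragment 2) | CC(C)=CCC(CC=C(C)C)(C(Cl)=O)C(Cl)=O | intermediate
7 | methyl (S)-glycidate | COC(=O)[C@@H]1CO1 | starting material
8 | (S)-1-(oxiran-2-yl)ethan-1-one (not isolated) | CC(=O)[C@@H]1CO1 | intermediate
9 | (S)-2-(oxiran-2-yl)propan-2-ol | CC(C)(O)[C@@H]1CO1 | intermediate
10 | (S)-triethyl{[2-(oxiran-2-yl)propan-2-yl]oxy}silane | CC[Si](CC)(CC)OC(C)(C)[C@@H]1CO1 | intermediate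
11 | 5-methylhexane-2,4-dione | CC(C)C(=O)CC(C)=O | starting material
12 | dilithium 5-methylhexa-1,3-diene-2,4-diolate (not isolated) | [Li+].[Li+].C=C([O-])C=C([O-])C(C)C | intermediate
13 | (S)-8-hydroxy-2,9-dimethyl-9-(triethylsilyloxy)decane-3,5-dione | CC(C)C(=O)CC(=O)CC[C@H](O)C(C)(C)O[Si](CC)(CC)CC | intermediate
14 | (5S)-2-hydroxy-2-(3-methyl-2-oxobutyl)-5-[2-(triethylsilyloxy)propan-2-yl]oxolane, anomers (not isolated) | CC(C)C(=O)CC1(O)CC[C@@H](C(C)(C)O[Si](CC)(CC)CC)O1 | intermediate
15 | (S,E)-3-methyl-1-[5-(2-triethylsilyloxypropan-2-yl)oxolan-2-ylidene]butan-2-one (fragment 1) | CC(C)C(=O)/C=C1/O[C@H](C(C)(C)O[Si](CC)(CC)CC)CC1 | intermediate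
16 | (S)-5-[(Z)-3-methyl-2-(trimethylsilyloxy)but-1-enyl]-2-[2-(triethylsilyloxy)propan-2-yl]-2,3-dihydrofuran (not isolated; enol silane geometry expected Z, of no consequence) | CC(C)/C(O[Si](C)(C)C)=C/C1=CC[C@@H](C(C)(C)O[Si](CC)(CC)CC)O1 | intermediate
17 | 2-({(5S)-2-[(E)-3-methyl-2-oxobutylidene]-5-[2-(triethylsilyloxy)propan-2-yl]oxolan-3-yl}carbonyl)-5-methyl-2-(3-methylbut-2-enyl)hex-4-enoyl chloride, C3a epimers (not isolated) | CC(C)C(=O)/C=C1/O[C@H](C(C)(C)O[Si](CC)(CC)CC)CC1C(=O)C(CC=C(C)C)(CC=C(C)C)C(Cl)=O | intermediate
18 | (2S)-7-[(Z)-1-hydroxy-2-methylpropylidene]-5,5-bis(3-methylbut-2-enyl)-2-[2-(triethylsilyloxy)propan-2-yl]-2,3-dihydro-1-benzofuran-4,6(5H,7H)-dione (O-triethylsilyl garcinielliptone HD) | CC(C)=CCC1(CC=C(C)C)C(=O)C2=C(O[C@H](C(C)(C)O[Si](CC)(CC)CC)C2)/C(=C(/O)C(C)C)C1=O | intermediate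
19 | garcinielliptone HD, (2S)-7-[(Z)-1-hydroxy-2-methylpropylidene]-2-(2-hydroxypropan-2-yl)-5,5-bis(3-methylbut-2-enyl)-2,3-dihydro-1-benzofuran-4,6(5H,7H)-dione | CC(C)=CCC1(CC=C(C)C)C(=O)C2=C(O[C@H](C(C)(C)O)C2)/C(=C(/O)C(C)C)C1=O | target

Total step count: 9. Longest linear sequence: 6 steps (steps 4 to 9, from 7).

Steps most likely to fail

1. Step 8. Several processes could defeat it:
- The diene may attack the neopentyl-type acyl chloride too slowly.
- Part of the enolisation may run toward the isopropyl side.
- The second acylation may go intermolecularly and build oligomers.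
- Acylation may end on oxygen.

The fallback builds the ring in two separately controlled, known operations, using a malonyl unit whose two ends differ. It sets out from 4 (and uses 15) and comes back at 18. Partial saponification of 4 (KOH, 1.0 equiv, EtOH, rt) should give the half ester 2-(ethoxycarbonyl)-5-methyl-2-(3-methylbut-2-enyl)hex-4-enoic acid F1. The chloroenamine of step 3 converts this into ethyl 2-(chlorocarbonyl)-5-methyl-2-(3-methylbut-2-enyl)hex-4-enoate F2. The lithium dienolate of 15 (LiN(SiMe3)2, 2.1 equiv, THF, −78 °C) is acylated by F2 in a crossed Claisen-type C-acylation, as practised on lithium dienolates of cyclic vinylogous esters. This should give ethyl 2-({(5S)-2-[(E)-3-methyl-2-oxobutylidene]-5-[2-(triethylsilyloxy)propan-2-yl]oxolan-3-yl}carbonyl)-5-methyl-2-(3-methylbut-2-enyl)hex-4-enoate F3. A Dieckmann condensation (KOtBu, THF, 0 °C to rt, then citric acid) closes C6-C7 onto the ethyl ester. With a single acyl chloride no oligomer can grow, and the open-chain stage can be purified. The closure is reversible up to the stabilised triketone enolate, so an O-acylated or C7-acylated isomer of the open-chain stage would be drawn to the same 18.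

2. Step 6. The triethylsilyl group may migrate from the tertiary to the secondary oxygen while the lithium alkoxide is alive. The opening may also be slow next to the bulky carbinol carbon, which would lengthen that exposure. The fallback moves the silylation behind ring closure. It sets out from 9 and comes back at 15. Compound 9 is turned into its lithium alkoxide (n-BuLi, 1.0 equiv, THF, −78 °C) and opened by 12 at the CH2 terminus, which should give (S)-8,9-dihydroxy-2,9-dimethyldecane-3,5-dione F4. The conditions of step 7 then close the kinetically favoured five-membered ring through the secondary hydroxyl, giving (S,E)-1-[5-(2-hydroxypropan-2-yl)oxolan-2-ylidene]-3-methylbutan-2-one F5. Et3SiOTf and 2,6-lutidine (CH2Cl2, −78 to 0 °C) silylate the free tertiary alcohol to 15.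

3. Step 4. The Grignard reagent or its chloride may open the epoxide alongside the ester addition, and the small, water-soluble, volatile product may be lost on isolation. The fallback masks the epoxide during the organometallic step. It sets out from 7 and comes back at 9. LiCl and AcOH in THF open 7 at the CH2 terminus to give methyl (R)-3-chloro-2-hydroxypropanoate F6; the descriptor changes only because CH2Cl now outranks the ester carbon. MeMgCl (3.2 equiv, THF, −40 to 0 °C) converts the ester into (R)-1-chloro-3-methylbutane-2,3-diol F7. K2CO3 in MeOH lets the secondary alkoxide displace the primary chloride, re-forming the epoxide of 9 with the C-O bond at the stereocentre intact.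

Further compounds
F1 | step 8 | 2-(ethoxycarbonyl)-5-methyl-2-(3-methylbut-2-enyl)hex-4-enoic acid | CCOC(=O)C(CC=C(C)C)(CC=C(C)C)C(=O)O
F2 | step 8 | ethyl 2-(chlorocarbonyl)-5-methyl-2-(3-methylbut-2-enyl)hex-4-enoate | CCOC(=O)C(CC=C(C)C)(CC=C(C)C)C(Cl)=O
F3 | step 8 | ethyl 2-({(5S)-2-[(E)-3-methyl-2-oxobutylidene]-5-[2-(triethylsilyloxy)propan-2-yl]oxolan-3-yl}carbonyl)-5-methyl-2-(3-methylbut-2-enyl)hex-4-enoate | CC(C)C(=O)/C=C1/O[C@H](C(C)(C)O[Si](CC)(CC)CC)CC1C(=O)C(CC=C(C)C)(CC=C(C)C)C(=O)OCC
F4 | step 6 | (S)-8,9-dihydroxy-2,9-dimethyldecane-3,5-dione | CC(C)C(=O)CC(=O)CC[C@H](O)C(C)(C)O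
F5 | step 6 | (S,E)-1-[5-(2-hydroxypropan-2-yl)oxolan-2-ylidene]-3-methylbutan-2-one | CC(C)C(=O)/C=C1/O[C@H](C(C)(C)O)CC1
F6 | step 4 | methyl (R)-3-chloro-2-hydroxypropanoate | COC(=O)[C@@H](O)CCl
F7 | step 4 | (R)-1-chloro-3-methylbutane-2,3-diol | CC(C)(O)[C@@H](O)CCl
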